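**Plan**

- Retrosynthetic cuts, in order: the O–benzyl bond (protecting group), C2–C3 of the pyridone (aldol-type condensation), N1–C8a (amidation of a ring enol triflate), C4–C4a (enolate acylation) and C5–octyl (conjugate addition).
- Enabling feature (quinolone numbering): along the N1(OMe)–C2(CH2OH)–C3(OMe)–C4(=O) edge of the pyridone ring, C3 is the alpha carbon of the C4 ketone and C2 can be the carbonyl carbon of an N-methoxy amide. The heteroaromatic ring can therefore close at C2=C3 on the finished carbocycle (C4a–C8a) with the N–O bond already present.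
- Forward order: the carbocycle comes from cyclohexenone; octyl and methoxyacetyl are added in one pot; the ring enol triflate is coupled with the N-methoxy amide at C8a; the pyridone ring closes last; the benzyl group is then removed.
- Stereochemistry: the only stereocentre, C5 (R), is set by the copper-catalysed enantioselective conjugate addition of step 1 and is not touched afterwards.

Key step: step 5

Assumption: diketone 5 is written in its diketo form although it should exist largely as the ring enol, its C2 is labile and left undefined, and the antipode of the ferrocenyl diphosphine in step 1 is the one that delivers the R centre.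

**Route**

Step 1
Reactants: 1 cyclohex-2-en-1-one; 2 octylmagnesium bromide; 3 methoxyacetyl chloride
Product: 5 (3R)-2-(methoxyacetyl)-3-octylcyclohexan-1-one, via magnesium enolate 4 (not isolated)
Conditions: CuCl (5 mol %), TaniaPhos ligand 1-[α-(dimethylamino)-2-(diphenylphosphino)benzyl]-2-(diphenylphosphino)ferrocene (single enantiomer, 6 mol %), 2 (1.15 equiv), Et2O, 0 °C; then 3 (1.3 equiv), −78 → 0 °C; aq NH4Cl
Reagents that add atoms: none
Why: Copper-catalysed asymmetric conjugate addition of a Grignard reagent sets C3 as R under control of the chiral diphosphine–CuCl complex, and the regiodefined, tightly ion-paired magnesium enolate 4 should undergo C-acylation by the acid chloride in ether at C2 (tandem conjugate addition–enolate acylation).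

Step 2
Reactants: 5 (3R)-2-(methoxyacetyl)-3-octylcyclohexan-1-one
Product: 6 (3R)-2-(methoxyacetyl)-3-octylcyclohex-1-en-1-yl trifluoromethanesulfonate
Conditions: NaH, Et2O, 0 °C; Tf2O, −78 → 0 °C
Reagents that add atoms: trifluoromethanesulfonic anhydride, O=S(=O)(OS(=O)(=O)C(F)(F)F)C(F)(F)F
Why: Enol triflate formation from a 1,3-dicarbonyl sodium enolate should occur on the ring oxygen, because the endocyclic enol avoids the allylic strain of a tetrasubstituted exocyclic alkene next to the octyl-bearing carbon, giving the vinylogous acyl triflate with the C1=C2 bond in the ring.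

Step 3
Reactants: 7 (benzyloxy)acetyl chloride
Product: 8 2-(benzyloxy)-N-methoxyacetamide
Conditions: MeONH2·HCl, K2CO3, EtOAc/H2O, 0 °C → rt
Reagents that add atoms: O-methylhydroxylamine hydrochloride, CON.Cl
Why: Schotten–Baumann N-acylation of O-methylhydroxylamine, whose only acylable site is nitrogen, gives the hydroxamate ester.

Step 4
Reactants: 6 (3R)-2-(methoxyacetyl)-3-octylcyclohex-1-en-1-yl trifluoromethanesulfonate; 8 2-(benzyloxy)-N-methoxyacetamide
Product: 9 (R)-2-(benzyloxy)-N-methoxy-N-[2-(methoxyacetyl)-3-octylcyclohex-1-en-1-yl]acetamide
Conditions: Pd2(dba)3 (2.5 mol %), Xantphos (7.5 mol %), Cs2CO3 (1.5 equiv), 1,4-dioxane, 60 °C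
Reagents that add atoms: none
Why: Buchwald–Hartwig-type amidation of an enol triflate: the electron-poor triflate adds readily to zerovalent palladium, carbonate deprotonates the acidic N-methoxy amide, the wide-bite-angle diphosphine promotes C–N reductive elimination, and any uncatalysed addition–elimination at the same carbon gives the same enamide.

Step 5
Reactants: 9 (R)-2-(benzyloxy)-N-methoxy-N-[2-(methoxyacetyl)-3-octylcyclohex-1-en-1-yl]acetamide
Product: 11 (5R)-2-[(benzyloxy)methyl]-1,3-dimethoxy-5-octyl-5,6,7,8-tetrahydroquinolin-4(1H)-one, via hemiaminal aldol adduct 10 (not isolated)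
Conditions: KOtBu (1.5 equiv), THF/t-BuOH, 0 °C → rt; aq NH4Cl
Reagents that add atoms: none
Why: tert-Butoxide enolises the methoxymethyl ketone, the enolate carbon (future C3) adds to the N-methoxy amide carbonyl (future C2) to give adduct 10, and E1cB loss of water aromatises the ring to the N-methoxy-4-pyridone. The closest known reaction is the Camps cyclisation of N-acylated ortho-aminoaryl ketones and N-acyl enaminones to 4-quinolones and 4-pyridones. The pyridone ring closes in a 6-(enolendo)-exo-trig mode. No stereocentre is formed, and C5 should be retained because its hydrogen is only cross-conjugated to the carbonyl and is not acidified. The step needs 4-pyridone rather than 2-pyridone formation; this is secured because the ketone CH2(OMe) is the site enolised, the N-alkoxy amide carbonyl is the better electrophile (weak nitrogen donation, shared with the enone), and the C4 ketone is a hindered vinylogous amide carbonyl. If the tetrahedral intermediate expels nitrogen instead, the resulting 1,3-diketone and N–H methoxy enaminone should recondense to the same ring.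

Step 6
Reactants: 11 (5R)-2-[(benzyloxy)methyl]-1,3-dimethoxy-5-octyl-5,6,7,8-tetrahydroquinolin-4(1H)-one
Product: 12 (5R)-2-(hydroxymethyl)-1,3-dimethoxy-5-octyl-5,6,7,8-tetrahydroquinolin-4(1H)-one
Conditions: H2 (1 atm), 10% Pd/C, EtOAc, rt
Reagents that add atoms: none
Why: Neutral catalytic hydrogenolysis of a benzyl ether should cleave only the benzylic C–O bond, since the N–OMe bond of a vinylogous hydroxamate and the pyridone ring are not reduced at atmospheric pressure over palladium.

**Compound list**

1 | cyclohex-2-en-1-one | O=C1C=CCCC1 | starting material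
2 | octylmagnesium bromide | CCCCCCCC[Mg]Br | starting material
3 | methoxyacetyl chloride | COCC(=O)Cl | starting material
4 | bromomagnesium (R)-3-octylcyclohex-1-en-1-olate | CCCCCCCC[C@@H]1CCCC(O[Mg]Br)=C1 | intermediate (not isolated)
5 | (3R)-2-(methoxyacetyl)-3-octylcyclohexan-1-one | CCCCCCCC[C@@H]1CCCC(=O)C1C(=O)COC | intermediate
6 | (3R)-2-(methoxyacetyl)-3-octylcyclohex-1-en-1-yl trifluoromethanesulfonate | CCCCCCCC[C@@H]1CCCC(OS(=O)(=O)C(F)(F)F)=C1C(=O)COC | intermediate
7 | (benzyloxy)acetyl chloride | O=C(Cl)COCc1ccccc1 | starting material
8 | 2-(benzyloxy)-N-methoxyacetamide | CONC(=O)COCc1ccccc1 | intermediate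
9 | (R)-2-(benzyloxy)-N-methoxy-N-[2-(methoxyacetyl)-3-octylcyclohex-1-en-1-yl]acetamide | CCCCCCCC[C@@H]1CCCC(N(OC)C(=O)COCc2ccccc2)=C1C(=O)COC | intermediate
10 | (5R)-2-[(benzyloxy)methyl]-2-hydroxy-1,3-dimethoxy-5-octyl-2,3,5,6,7,8-hexahydroquinolin-4(1H)-one (C2 and C3 undefined) | CCCCCCCC[C@@H]1CCCC2=C1C(=O)C(OC)C(O)(COCc3ccccc3)N2OC | intermediate (not isolated)
11 | (5R)-2-[(benzyloxy)methyl]-1,3-dimethoxy-5-octyl-5,6,7,8-tetrahydroquinolin-4(1H)-one | CCCCCCCC[C@@H]1CCCc2c1c(=O)c(OC)c(COCc3ccccc3)n2OC | intermediate
12 | (5R)-2-(hydroxymethyl)-1,3-dimethoxy-5-octyl-5,6,7,8-tetrahydroquinolin-4(1H)-one | CCCCCCCC[C@@H]1CCCc2c1c(=O)c(OC)c(CO)n2OC | target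

**Step count**

Total steps: 6. Longest linear sequence: 5 steps (1, 2, 4, 5, 6); step 3 is a one-step side branch.

**Steps most likely to fail**

1. Step 4. The coupling must occur at a tetrasubstituted, flanked carbon with an ambident N-alkoxy amidate. Reductive elimination may be slow, the triflyl group may be transferred to the amidate (attack at sulfur, returning 5), or vinylation may go to oxygen instead of nitrogen. Fallback: starting from 6, O-methylhydroxylamine (MeONH2·HCl, K2CO3, MeCN, 0 °C) should displace triflate by addition–elimination to give (R)-2-methoxy-1-[2-(methoxyamino)-6-octylcyclohex-1-en-1-yl]ethan-1-one F1, in equilibrium with its oxime ether tautomer. Deprotonation (NaH, THF, 0 °C) and acylation with 7 should then give the enamide, any O-acyl isomer being expected to pass to the N-acyl compound by 1,5-acyl shift. The route is rejoined at 9.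

2. Step 5. The base may attack the activated amide intermolecularly (loss of the benzyloxyacetyl group), or enolisation on the amide side may lead to closure onto the C4 ketone in the 2-pyridone sense. Fallback: starting from 6, the same aminolysis gives the enaminone F1. Double deprotonation (LDA, 2.2 equiv, THF, −78 °C; N–H first, then the methoxymethyl carbon) and C-acylation with methyl (benzyloxy)acetate should give (R)-4-(benzyloxy)-2-methoxy-1-[2-(methoxyamino)-6-octylcyclohex-1-en-1-yl]butane-1,3-dione F2. Warming F2 in AcOH should close the ring by condensation of nitrogen with the new ketone and loss of water, so the C2–C3 bond is made intermolecularly and the ring closes at N1–C2. The route is rejoined at 11.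

3. Step 1. Enolate 4 may be acylated on oxygen, the acidic product may protonate unreacted enolate, or residual Grignard reagent may consume 3. Fallback: starting from 1 and 2, the same copper-catalysed addition is run and enolate 4 is trapped with methoxyacetaldehyde (tandem conjugate addition–aldol) to give (3R)-2-(1-hydroxy-2-methoxyethyl)-3-octylcyclohexan-1-one F3 as a diastereomer mixture. Oxidation with Dess–Martin periodinane (CH2Cl2, rt) should then give the diketone. The route is rejoined at 5.

**Further compounds**

F1 | step 4 | (R)-2-methoxy-1-[2-(methoxyamino)-6-octylcyclohex-1-en-1-yl]ethan-1-one | CCCCCCCC[C@@H]1CCCC(NOC)=C1C(=O)COC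
F2 | step 5 | (R)-4-(benzyloxy)-2-methoxy-1-[2-(methoxyamino)-6-octylcyclohex-1-en-1-yl]butane-1,3-dione | CCCCCCCC[C@@H]1CCCC(NOC)=C1C(=O)C(OC)C(=O)COCc2ccccc2
F3 | step 1 | (3R)-2-(1-hydroxy-2-methoxyethyl)-3-octylcyclohexan-1-one | CCCCCCCC[C@@H]1CCCC(=O)C1C(O)COC
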